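## Analysis of the target

The target 30 is a 15-membered benzoate macrolactone (ring atoms: the ester O and C=O, three arene carbons, C1, C2 and C7–C14) that shares its C2–C7 bond with a cyclohexene (C2–C7). The numbering used throughout is: C1 benzylic CH2, C2=C3 tetrasubstituted alkene (methyl on C3), C4, C5, C6 (CHBr), C7 (quaternary, methyl), C8, C9, C10 (CHBr), C11 (C(CH3)OH), C12, C13, C14 (CH–O, bearing isopropenyl). The five stereocentres fall into three groups. C6/C7 are 6S,7S, with bromine cis to the C7 methyl and trans to C8. C10/C11 are 10R,11S, an anti bromohydrin that corresponds to anti addition across an E-alkene. C14 is S and stands alone. The groups are separated by two methylene units each, so none can steer another, and each has to come from reagent control or chirality transfer. Sensitive groups are the bromohydrin (any alkoxide at O11 closes to the epoxide), the neopentylic secondary bromide at C6 (it cannot be made by displacement), the allylic benzoate at C14 (acid or zerovalent palladium can ionise it), and the free phenol. The hard points are the C6 bromide beside a quaternary carbon in one absolute sense, and the closure of a 15-membered ring through a tetrasubstituted alkene carbon. The strategy rests on the C1–C2 bond: C2 is the enol carbon of a 2,6-dimethyl-2-alkylcyclohexanone whose other α-carbon, C7, is quaternary, so an enol triflate can only form towards C3, and the benzylic carbon C1 can be the organozinc partner.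

## Retrosynthetic reasoning

30 ⇒ 29. Only two acid-labile groups are removed last: the silyl ether on O11 and the acetal on the phenol. Both fall under one mildly acidic treatment, so the C11 alkoxide is never formed next to the C10 bromide.

29 ⇒ 27 (through 28). The C1–C2 bond is cut. It is the only ring bond that joins a benzylic sp3 carbon to an sp2 carbon, and the polarity is the natural one: benzylic nucleophile, C2 electrophile as its enol triflate. One step then gives the macrocycle and places the alkene, with no stereocentre at risk. The forward reaction has to metalate the benzylic bromide beside two secondary bromides and has to cyclise rather than oligomerise.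

27 ⇒ 21 + 24 (through 25 and 26). The ester C–O bond is cut. A benzylic bromide would not survive an esterification, because it would alkylate the carboxylate or the acylation catalyst. The arene is therefore brought in as the aldehyde 24 and turned into the bromide only after the ester stands.

21 ⇒ 18 (through 19 and 20). The C10–Br bond goes back to a trans-epoxide opened at the secondary carbon with inversion. This is exactly the anti relationship of the bromohydrin. The ether on O14 (oxidatively removable) is orthogonal to the silyl ether on O11.

18 ⇒ 15 (through 16). The epoxide goes back to the E-alkene by reagent-controlled epoxidation, since no stereocentre is near enough to help. The triflate goes back to the ketone. Epoxidation is done while C2 is still a ketone, so C10=C11 is the only electron-rich alkene.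

15 ⇒ 5 + 13 (through 14). The C9–C10 sp3–sp2 bond is cut. This is the most convergent division: a ring block with C6/C7 and a chain block with C14 and the E-alkene geometry.

5 ⇒ 3 ⇒ 2 ⇒ 1. The C6–Br bond and the C7 quaternary centre go back together to a tertiary allylic alcohol. Electrophilic bromine on the ring alkene and a 1,2-shift of the vinyl group give the bromide trans to the migrated group. The carbinol centre of 2 carries the absolute configuration, and it is set by a catalytic asymmetric addition to enone 1.

13 ⇒ 12 ⇒ 11 ⇒ 10 ⇒ 9 ⇒ 8 ⇒ 6. The C14 centre comes from a catalyst-controlled reduction of enone 11. The E-iodoalkene comes from methylmetalation of the alkyne 6.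

24 ⇒ 23 ⇒ 22. The arene needs only protection of the phenol and ester hydrolysis.

## Alternatives that were turned down

Alternative 1: The C10–Br and C11–O bonds would be made together on the E-alkenoic acid A1 (C14 as the carboxyl carbon, cyclohexene and C1–aryl bond already present). An electrophilic bromine source under a dimeric cinchona-alkaloid catalyst would add to C10=C11 while the carboxylate closes 5-exo on C11, anti to bromine, to give the bromo γ-lactone A2.
- For it: both centres and the regiochemistry come from one catalytic step, and the tether guarantees oxygen at the tertiary carbon. On this point it is stronger than the chosen route, which needs an epoxidation and an intermolecular bromide opening whose regiochemistry rests on the reagent.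
- Against it: A1 contains the tetrasubstituted C2=C3 alkene, which is more electron-rich than C10=C11 and competes for bromine. Trisubstituted alkenoic acids are a less favourable class for this catalyst than 1,1-disubstituted ones.
- Against it: after A2 the lactone carbonyl must still become the C14 carbinol with its isopropenyl group. Acyl addition frees the C11 alkoxide next to C10–Br, which closes to the epoxide. The resulting ketone then has to be reduced with no neighbour to guide it, and the macrocycle remains to be closed.
- Comparison: the chosen route sets C14 early on a small fragment, makes the bromohydrin when no competing alkene is present, and needs only a deprotection after the ring closure.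

Alternative 2: The C2–C7 and C6–Br bonds would be made across the ring of the 19-membered macrocyclic diene A3. A bromosulfonium bromonium donor would attack C6=C7, C2 would add to C7 across the ring, and loss of the C2 proton would give A4, the target as its C11 trifluoroacetate and aryl acetate.
- For it: it follows the likely biogenesis, builds one ring, two bonds and two stereocentres in one step, and is the shortest of the four. On step count and convergence it is stronger.
- Against it: bromine must choose C6=C7 over the equally substituted C2=C3 and the isopropenyl group. The face of attack is set only by the conformation of a floppy 19-membered ring, so the sense of the new C6/C7 pair relative to C10, C11 and C14 is not predictable. The cation at C3 can lose a proton in three directions, and the arene can trap it.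
- Comparison: the chosen route gives up brevity but fixes the C6/C7 configuration by chirality transfer from one carbinol and the alkene position by the only possible enol triflate.

Alternative 3: The aryl–carbonyl and carbonyl–O14 bonds would be made by carbonylative ring closure under a palladium catalyst, from the aryl iodide seco alcohol A5 to the macrolactone A6.
- For it: the ring closes by C–O bond formation at an acylpalladium, which is less demanding sterically than C–C formation at a tetrasubstituted carbon, and no benzylic organometallic has to coexist with the rest of the molecule. On the ease of the ring-closing event itself it is as strong or stronger.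
- Against it: the hindered secondary allylic hydroxyl is a poor trap for the acyl complex, so heat and base are needed. Under those conditions the two secondary bromides and the allylic C–O bond are exposed to zerovalent palladium for a long time, and the aryl palladium can add to the isopropenyl group.
- Against it: the C1–C2 bond at the tetrasubstituted carbon still has to be made beforehand, so the hardest bond is moved, not removed.
- Comparison: the chosen route forms that bond and the ring together at 50 °C or below, and the seco compound is assembled by an ordinary esterification.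

Key step: step 21

Remark: compounds 5, 14, 15 and 16 are carried as mixtures of epimers at C3, a centre that step 12 erases; the ligand antipode in step 1 is the one that sends the vinyl group to the Si face of the carbonyl.

## Route

Step 1
Reactants: 1 2-methylcyclohex-2-en-1-one
Product: 2 (1S)-1-ethenyl-2-methylcyclohex-2-en-1-ol
Conditions: (CH2=CH)2Zn, Ti(OiPr)4, chiral trans-cyclohexane-1,2-diamine bis(hydroxycamphorsulfonamide) ligand (10 mol %), toluene, rt
Reagents that add atoms: divinylzinc, C=C[Zn]C=C
Why: Catalytic asymmetric 1,2-addition of a vinylzinc reagent to a ketone under a chiral titanium bis(sulfonamide) diol complex; 2-substituted cyclohexenones suit this catalyst type because the two flanks of the carbonyl differ strongly, and Si-face delivery should set the carbinol centre S.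

Step 2
Reactants: 2 (1S)-1-ethenyl-2-methylcyclohex-2-en-1-ol
Product: 3 (2S,3S)-3-bromo-2-ethenyl-2-methylcyclohexan-1-one
Conditions: N-bromosuccinimide, NaHCO3, CH2Cl2, −40 → 0 °C
Reagents that add atoms: N-bromosuccinimide, O=C1CCC(=O)N1Br
Why: Bromonium-induced semipinacol rearrangement: bromine adds to the trisubstituted ring alkene on the hydroxyl face, the pseudoaxial vinyl group shifts from the carbinol carbon to C7 anti to the new C–Br bond, and the carbinol becomes the ketone. The shift is suprafacial, so the S carbinol should be translated into 6S,7S with bromine trans to vinyl and cis to methyl; a bromonium ion on the other face cannot give this skeleton, so it costs yield, not purity.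

Step 3
Reactants: 3 (2S,3S)-3-bromo-2-ethenyl-2-methylcyclohexan-1-one
Product: 5 (2S,3S)-3-bromo-2-ethenyl-2,6-dimethylcyclohexan-1-one (6RS), via lithium enolate 4 (not isolated)
Conditions: LiN(iPr)2, THF, −78 °C; MeI, −78 → −20 °C
Reagents that add atoms: iodomethane, CI
Why: Kinetic enolate methylation; the quaternary C7 leaves only the C3 hydrogens, and the bromide has no acidic hydrogen between itself and the carbonyl, so it cannot be lost through the enolate. The new C3 centre is not controlled and disappears in step 12.

Step 4
Reactants: 6 pent-4-yn-1-ol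
Product: 8 (4E)-5-iodo-4-methylpent-4-en-1-ol, via alkenylalane 7 (not isolated)
Conditions: Me3Al, Cp2ZrCl2 (cat.), CH2Cl2, 0 °C → rt; I2, THF, −30 °C
Reagents that add atoms: trimethylaluminium, C[Al](C)C; iodine, II
Why: Zirconium-catalysed carboalumination (Negishi) adds methyl and aluminium syn to the terminal alkyne with methyl on the internal carbon; iodinolysis with retention should give the E-iodoalkene.

Step 5
Reactants: 8 (4E)-5-iodo-4-methylpent-4-en-1-ol
Product: 9 (4E)-5-iodo-4-methylpent-4-enal
Conditions: Dess–Martin periodinane, NaHCO3, CH2Cl2, 0 °C → rt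
Reagents that add atoms: none
Why: Dess–Martin oxidation of a primary alcohol; neutral conditions leave the iodoalkene untouched.

Step 6
Reactants: 9 (4E)-5-iodo-4-methylpent-4-enal
Product: 10 rac-(6E)-7-iodo-2,6-dimethylhepta-1,6-dien-3-ol
Conditions: CH2=C(CH3)MgBr, THF, −78 °C
Reagents that add atoms: isopropenylmagnesium bromide, C=C(C)[Mg]Br
Why: Grignard addition to the aldehyde; the racemate is accepted because the centre is reset in steps 7 and 8.

Step 7
Reactants: 10 rac-(6E)-7-iodo-2,6-dimethylhepta-1,6-dien-3-ol
Product: 11 (6E)-7-iodo-2,6-dimethylhepta-1,6-dien-3-one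
Conditions: Dess–Martin periodinane, NaHCO3, CH2Cl2, 0 °C
Reagents that add atoms: none
Why: Dess–Martin oxidation of a secondary allylic alcohol to the enone, which is used at once because α-methylene ketones dimerise on standing.

Step 8
Reactants: 11 (6E)-7-iodo-2,6-dimethylhepta-1,6-dien-3-one
Product: 12 (3S,6E)-7-iodo-2,6-dimethylhepta-1,6-dien-3-ol
Conditions: (R)-2-methyl-CBS-oxazaborolidine (20 mol %), catecholborane, toluene, −78 °C
Reagents that add atoms: none
Why: Corey–Bakshi–Shibata reduction; the α-branched isopropenyl group acts as the large substituent and the primary alkyl chain as the small one, so the R-configured oxazaborolidine should deliver hydride to give the 3S alcohol (C14 of the target).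

Step 9
Reactants: 12 (3S,6E)-7-iodo-2,6-dimethylhepta-1,6-dien-3-ol
Product: 13 1-({[(3S,6E)-7-iodo-2,6-dimethylhepta-1,6-dien-3-yl]oxy}methyl)-4-methoxybenzene
Conditions: NaH, 4-methoxybenzyl chloride, Bu4NI (cat.), THF/DMF, 0 °C → rt
Reagents that add atoms: 4-methoxybenzyl chloride, COc1ccc(CCl)cc1
Why: Williamson etherification; the C–O bond at the stereocentre is not touched, and the iodoalkene has no hydrogen placed for elimination.

Step 10
Reactants: 5 (2S,3S)-3-bromo-2-ethenyl-2,6-dimethylcyclohexan-1-one (6RS); 13 1-({[(3S,6E)-7-iodo-2,6-dimethylhepta-1,6-dien-3-yl]oxy}methyl)-4-methoxybenzene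
Product: 15 (2S,3S)-3-bromo-2-{(3E,7S)-7-[(4-methoxyphenyl)methoxy]-4,8-dimethylnona-3,8-dien-1-yl}-2,6-dimethylcyclohexan-1-one (6RS), via B-alkyl-9-BBN borane 14 (not isolated)
Conditions: 9-BBN, THF, 0 °C → rt; then 13, PdCl2(dppf), AsPh3, Cs2CO3, DMF/H2O, rt
Reagents that add atoms: none
Why: Anti-Markovnikov hydroboration of the vinyl group (9-BBN should take the terminal alkene much faster than the hindered ketone) followed by B-alkyl Suzuki–Miyaura coupling, which forms C9–C10 with retention of the E geometry. The secondary bromide is inert to this catalyst at room temperature.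

Step 11
Reactants: 15 the coupled ketone with the C10=C11 E-alkene and the C14 4-methoxybenzyl ether
Product: 16 (2S,3S)-3-bromo-2-{2-[(2S,3S)-3-{(3S)-3-[(4-methoxyphenyl)methoxy]-4-methylpent-4-en-1-yl}-3-methyloxiran-2-yl]ethyl}-2,6-dimethylcyclohexan-1-one (6RS), the 10S,11S-epoxide
Conditions: L-fructose-derived Shi ketone (30 mol %), KHSO5, K2CO3, Bu4NHSO4, MeCN/dimethoxymethane/aq. Na2B4O7 buffer, 0 °C
Reagents that add atoms: potassium peroxymonosulfate, [K+].[O-]S(=O)(=O)OO
Why: Shi epoxidation through a chiral dioxirane; the trisubstituted E-alkene should react, while the 1,1-disubstituted alkene with an allylic oxygen is both a poor substrate and deactivated. The D-fructose catalyst gives R,R epoxides from alkenes of this type, so its enantiomer is needed for 10S,11S.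

Step 12
Reactants: 16 the 10S,11S-epoxy ketone
Product: 18 (5S,6S)-5-bromo-6-{2-[(2S,3S)-3-{(3S)-3-[(4-methoxyphenyl)methoxy]-4-methylpent-4-en-1-yl}-3-methyloxiran-2-yl]ethyl}-2,6-dimethylcyclohex-1-en-1-yl trifluoromethanesulfonate, via potassium enolate 17 (not isolated)
Conditions: KN(SiMe3)2, THF, −78 °C; PhNTf2, −78 → 0 °C
Reagents that add atoms: N-phenylbis(trifluoromethanesulfonimide), O=S(=O)(N(c1ccccc1)S(=O)(=O)C(F)(F)F)C(F)(F)F
Why: Enolate O-triflation; C7 is quaternary, so deprotonation can only occur at C3 and the alkene is fixed at C2=C3. The C3 epimers converge here.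

Step 13
Reactants: 18 the enol triflate 10S,11S-epoxide
Product: 19 the bromohydrin (6S,7S,10R,11S,14S): C2 enol triflate, C6 and C10 bromides, free C11 hydroxyl, C14 4-methoxybenzyl ether
Conditions: Li2NiBr4, THF, 0 °C → rt
Reagents that add atoms: dilithium tetrabromonickelate, [Li+].[Li+].Br[Ni-2](Br)(Br)Br
Why: Epoxide opening by a soft bromide source that follows SN2 regiochemistry: attack at the less substituted C10 with inversion, C11–O untouched. This should give the 10R,11S anti bromohydrin; the neopentylic C6 bromide and the triflate are inert.

Step 14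
Reactants: 19 the bromohydrin
Product: 20 the C11 trimethylsilyl ether of 19 (6S,7S,10R,11S,14S)
Conditions: Me3SiOTf, 2,6-lutidine, CH2Cl2, −78 °C
Reagents that add atoms: trimethylsilyl trifluoromethanesulfonate, C[Si](C)(C)OS(=O)(=O)C(F)(F)F
Why: Silylation of the tertiary alcohol under non-nucleophilic base; it blocks both closure to the epoxide and protonolysis of the later organozinc.

Step 15
Reactants: 20 the C11 silyl ether with the C14 4-methoxybenzyl ether
Product: 21 the C14 alcohol (6S,7S,10R,11S,14S): C2 enol triflate, C6 and C10 bromides, C11 trimethylsilyl ether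
Conditions: DDQ, CH2Cl2/pH 7 buffer, 0 °C
Reagents that add atoms: none
Why: Oxidative cleavage of the 4-methoxybenzyl ether; the buffered, non-acidic medium should spare the tertiary silyl ether, and the electron-poor enol triflate alkene is not oxidised.

Step 16
Reactants: 22 methyl 3-formyl-4-hydroxybenzoate
Product: 23 methyl 3-formyl-4-(methoxymethoxy)benzoate
Conditions: MeOCH2Cl, iPr2NEt, CH2Cl2, 0 °C → rt
Reagents that add atoms: chloromethyl methyl ether, COCCl
Why: O-alkylation of the phenol to the methoxymethyl acetal.

Step 17
Reactants: 23 methyl 3-formyl-4-(methoxymethoxy)benzoate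
Product: 24 3-formyl-4-(methoxymethoxy)benzoic acid
Conditions: LiOH, THF/MeOH/H2O, rt; then dilute HCl to pH 4, 0 °C
Reagents that add atoms: lithium hydroxide, [Li+].[OH-]
Why: Saponification; the non-enolisable aryl aldehyde and the acetal tolerate dilute hydroxide and a brief cold acidification.

Step 18
Reactants: 21 the C14 alcohol; 24 3-formyl-4-(methoxymethoxy)benzoic acid
Product: 25 the C14 3-formyl-4-(methoxymethoxy)benzoate of 21 (6S,7S,10R,11S,14S)
Conditions: EDC·HCl, DMAP, CH2Cl2, 0 °C → rt
Reagents that add atoms: none
Why: Carbodiimide (Steglich) esterification; acylation at oxygen keeps the C14 configuration, and the aldehyde stands in for the benzylic bromide, which would alkylate the carboxylate and the catalyst.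

Step 19
Reactants: 25 the aldehyde ester
Product: 26 the benzylic alcohol: C14 3-(hydroxymethyl)-4-(methoxymethoxy)benzoate (6S,7S,10R,11S,14S)
Conditions: NaBH4, THF/MeOH, −20 °C
Reagents that add atoms: none
Why: Chemoselective borohydride reduction of the aryl aldehyde; ester, enol triflate, alkyl bromides and silyl ether do not react at this temperature.

Step 20
Reactants: 26 the benzylic alcohol
Product: 27 the seco ester with benzylic bromide and cyclohexenyl triflate: C14 3-(bromomethyl)-4-(methoxymethoxy)benzoate, C11 trimethylsilyl ether (6S,7S,10R,11S,14S)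
Conditions: CBr4, PPh3, CH2Cl2, 0 °C
Reagents that add atoms: tetrabromomethane, BrC(Br)(Br)Br
Why: Appel bromination of the primary benzylic alcohol under neutral conditions; the bromide is used at once because an ortho-alkoxybenzyl bromide ionises easily.

Step 21
Reactants: 27 the seco ester with benzylic bromide and cyclohexenyl triflate
Product: 29 the macrolactone with C11 trimethylsilyl ether and phenol methoxymethyl ether (6S,7S,10R,11S,14S), via arylmethylzinc bromide 28 (not isolated)
Conditions: Zn dust, LiCl, THF, 0 °C; then syringe-pump addition to Pd(OAc)2 (10 mol %), 2-dicyclohexylphosphino-2′,6′-dimethoxybiphenyl (20 mol %), THF, 50 °C, final concentration 1 mM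
Reagents that add atoms: none
Why: Zinc, solubilised by LiCl, inserts into the benzylic C–Br bond at 0 °C, where the two secondary alkyl bromides insert far more slowly, and gives 28. Zerovalent palladium, formed from Pd(OAc)2 by a little of the organozinc, adds oxidatively to the C2–OTf bond; the benzyl group is then transferred from zinc to palladium within the same molecule and reductive elimination forms C1–C2. The closest known reaction is the intermolecular Negishi coupling of benzylic zinc halides with hindered cycloalkenyl triflates. The 15-membered ring closes in the reductive elimination from a 16-membered palladacycle, with the new bond in the ring and C2=C3 exocyclic to it. No stereocentre is formed, and the alkene position is fixed because the triflate could only be made towards C3. The step needs chemoselective metalation, secured by the reactivity order of the three C–Br bonds. It also needs cyclisation over oligomerisation, secured by slow addition so that each molecule meets the catalyst at high dilution. The allylic benzoate must survive zerovalent palladium; oxidative addition to the triflate with the electron-rich biarylphosphine should outrun its ionisation at 50 °C or below.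

Step 22
Reactants: 29 the protected macrolactone
Product: 30 CNP0305154.1 (6S,7S,10R,11S,14S)
Conditions: HCl (1.25 M in MeOH), THF, 0 °C → rt
Reagents that add atoms: none
Why: Acid-catalysed methanolysis removes the tertiary trimethylsilyl ether and the aryl methoxymethyl acetal in one operation; the bromohydrin is stable to acid, and no alkoxide that could close to the epoxide is formed.

## Compound list

1 | 2-methylcyclohex-2-en-1-one | CC1=CCCCC1=O | starting material
2 | (1S)-1-ethenyl-2-methylcyclohex-2-en-1-ol | C=C[C@@]1(O)CCCC=C1C | intermediate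
3 | (2S,3S)-3-bromo-2-ethenyl-2-methylcyclohexan-1-one | C=C[C@@]1(C)C(=O)CCC[C@@H]1Br | intermediate
4 | lithium (5S,6S)-5-bromo-6-ethenyl-6-methylcyclohex-1-en-1-olate (not isolated) | C=C[C@@]1(C)C(O[Li])=CCC[C@@H]1Br | intermediate
5 | (2S,3S)-3-bromo-2-ethenyl-2,6-dimethylcyclohexan-1-one (6RS) | C=C[C@@]1(C)C(=O)C(C)CC[C@@H]1Br | intermediate
6 | pent-4-yn-1-ol | C#CCCCO | starting material
7 | (E)-alkenyl(dimethyl)alane from 6, O-aluminated (not isolated) | C[Al](C)/C=C(\C)CCCO[Al](C)C | intermediate
8 | (4E)-5-iodo-4-methylpent-4-en-1-ol | OCCC/C(C)=C/I | intermediate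
9 | (4E)-5-iodo-4-methylpent-4-enal | O=CCC/C(C)=C/I | intermediate
10 | rac-(6E)-7-iodo-2,6-dimethylhepta-1,6-dien-3-ol | C=C(C)C(O)CC/C(C)=C/I | intermediate
11 | (6E)-7-iodo-2,6-dimethylhepta-1,6-dien-3-one | C=C(C)C(=O)CC/C(C)=C/I | intermediate
12 | (3S,6E)-7-iodo-2,6-dimethylhepta-1,6-dien-3-ol | C=C(C)[C@@H](O)CC/C(C)=C/I | intermediate
13 | 1-({[(3S,6E)-7-iodo-2,6-dimethylhepta-1,6-dien-3-yl]oxy}methyl)-4-methoxybenzene | C=C(C)[C@@H](OCc1ccc(OC)cc1)CC/C(C)=C/I | intermediate
14 | (2S,3S)-2-[2-(9-borabicyclo[3.3.1]nonan-9-yl)ethyl]-3-bromo-2,6-dimethylcyclohexan-1-one (6RS, not isolated) | B1(C2CCCC1CCC2)CC[C@@]3(C)C(=O)C(C)CC[C@@H]3Br | intermediate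
15 | (2S,3S)-3-bromo-2-{(3E,7S)-7-[(4-methoxyphenyl)methoxy]-4,8-dimethylnona-3,8-dien-1-yl}-2,6-dimethylcyclohexan-1-one (6RS) | C=C(C)[C@@H](OCc1ccc(OC)cc1)CC/C(C)=C/CC[C@@]1(C)C(=O)C(C)CC[C@@H]1Br | intermediate
16 | (2S,3S)-3-bromo-2-{2-[(2S,3S)-3-{(3S)-3-[(4-methoxyphenyl)methoxy]-4-methylpent-4-en-1-yl}-3-methyloxiran-2-yl]ethyl}-2,6-dimethylcyclohexan-1-one (6RS) | C=C(C)[C@@H](OCc1ccc(OC)cc1)CC[C@]1(C)O[C@H]1CC[C@@]2(C)C(=O)C(C)CC[C@@H]2Br | intermediate
17 | potassium enolate of 16 (not isolated) | C=C(C)[C@@H](OCc1ccc(OC)cc1)CC[C@]1(C)O[C@H]1CC[C@@]2(C)C(O[K])=C(C)CC[C@@H]2Br | intermediate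
18 | (5S,6S)-5-bromo-6-{2-[(2S,3S)-3-{(3S)-3-[(4-methoxyphenyl)methoxy]-4-methylpent-4-en-1-yl}-3-methyloxiran-2-yl]ethyl}-2,6-dimethylcyclohex-1-en-1-yl trifluoromethanesulfonate | C=C(C)[C@@H](OCc1ccc(OC)cc1)CC[C@]1(C)O[C@H]1CC[C@@]2(C)C(OS(=O)(=O)C(F)(F)F)=C(C)CC[C@@H]2Br | intermediate
19 | bromohydrin (6S,7S,10R,11S,14S): C2 enol triflate, 6,10-dibromide, C11 hydroxyl, C14 4-methoxybenzyl ether | C=C(C)[C@@H](OCc1ccc(OC)cc1)CC[C@](C)(O)[C@H](Br)CC[C@@]1(C)C(OS(=O)(=O)C(F)(F)F)=C(C)CC[C@@H]1Br | intermediate
20 | C11 trimethylsilyl ether of 19 | C=C(C)[C@@H](OCc1ccc(OC)cc1)CC[C@](C)(O[Si](C)(C)C)[C@H](Br)CC[C@@]1(C)C(OS(=O)(=O)C(F)(F)F)=C(C)CC[C@@H]1Br | intermediate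
21 | C14 alcohol (6S,7S,10R,11S,14S): C2 enol triflate, 6,10-dibromide, C11 trimethylsilyl ether | C=C(C)[C@@H](O)CC[C@](C)(O[Si](C)(C)C)[C@H](Br)CC[C@@]1(C)C(OS(=O)(=O)C(F)(F)F)=C(C)CC[C@@H]1Br | intermediate
22 | methyl 3-formyl-4-hydroxybenzoate | COC(=O)c1ccc(O)c(C=O)c1 | starting material
23 | methyl 3-formyl-4-(methoxymethoxy)benzoate | COC(=O)c1ccc(OCOC)c(C=O)c1 | intermediate
24 | 3-formyl-4-(methoxymethoxy)benzoic acid | OC(=O)c1ccc(OCOC)c(C=O)c1 | intermediate
25 | C14 3-formyl-4-(methoxymethoxy)benzoate of 21 | C=C(C)[C@@H](OC(=O)c1ccc(OCOC)c(C=O)c1)CC[C@](C)(O[Si](C)(C)C)[C@H](Br)CC[C@@]1(C)C(OS(=O)(=O)C(F)(F)F)=C(C)CC[C@@H]1Br | intermediate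
26 | C14 3-(hydroxymethyl)-4-(methoxymethoxy)benzoate of 21 | C=C(C)[C@@H](OC(=O)c1ccc(OCOC)c(CO)c1)CC[C@](C)(O[Si](C)(C)C)[C@H](Br)CC[C@@]1(C)C(OS(=O)(=O)C(F)(F)F)=C(C)CC[C@@H]1Br | intermediate
27 | seco ester with benzylic bromide and cyclohexenyl triflate (C11 trimethylsilyl ether, phenol methoxymethyl ether) | C=C(C)[C@@H](OC(=O)c1ccc(OCOC)c(CBr)c1)CC[C@](C)(O[Si](C)(C)C)[C@H](Br)CC[C@@]1(C)C(OS(=O)(=O)C(F)(F)F)=C(C)CC[C@@H]1Br | intermediate
28 | arylmethylzinc bromide of 27 (not isolated) | C=C(C)[C@@H](OC(=O)c1ccc(OCOC)c(C[Zn]Br)c1)CC[C@](C)(O[Si](C)(C)C)[C@H](Br)CC[C@@]1(C)C(OS(=O)(=O)C(F)(F)F)=C(C)CC[C@@H]1Br | intermediate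
29 | macrolactone with C11 trimethylsilyl ether and phenol methoxymethyl ether (6S,7S,10R,11S,14S) | C=C(C)[C@@H]1CC[C@](C)(O[Si](C)(C)C)[C@H](Br)CC[C@@]2(C)C(=C(C)CC[C@@H]2Br)Cc2cc(ccc2OCOC)C(=O)O1 | intermediate
30 | CNP0305154.1 (6S,7S,10R,11S,14S) | C=C(C)[C@@H]1CC[C@](C)(O)[C@H](Br)CC[C@@]2(C)C(=C(C)CC[C@@H]2Br)Cc2cc(ccc2O)C(=O)O1 | target

## Step count and least certain steps

Total: 22 steps. Longest linear sequence: 17 steps (from 6 through steps 4–9, 10–15 and 18–22).

Step 21 (key step).
- What may go wrong: intermolecular coupling to dimers and oligomers, because oxidative addition at the hindered tetrasubstituted triflate is slow and the zinc reagent waits.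
- What may go wrong: protonolysis of the benzylic zinc before it is transferred to palladium.
- What may go wrong: ionisation of the C14 allylic benzoate by zerovalent palladium.
- Fallback (sets out from 21 and uses 23, returns at 29): the two ring-forming events are exchanged, so the C1–C2 bond is made between separate molecules and the ring is closed at the ester, where the allylic ester never meets palladium. NaBH4 reduces 23 to methyl 3-(hydroxymethyl)-4-(methoxymethoxy)benzoate F1. CBr4/PPh3 gives methyl 3-(bromomethyl)-4-(methoxymethoxy)benzoate F2. Zn/LiCl in THF gives the arylmethylzinc bromide F3. F3 in excess is coupled with triflate 21 under Pd(OAc)2 and the same biarylphosphine to the C14-hydroxy methyl ester F4; the free secondary hydroxyl is tolerated by benzylic zinc halides in such couplings. Me3SnOH in 1,2-dichloroethane at 70 °C cleaves the methyl ester to the seco acid F5 without forming an alkoxide. Yamaguchi macrolactonisation (2,4,6-trichlorobenzoyl chloride, Et3N; then DMAP, toluene, high dilution) closes the ring to 29.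

Step 1.
- What may go wrong: erosion of enantioselectivity, because the unsubstituted vinylzinc reagent is more reactive than the substituted alkenylzinc reagents usual for this catalyst and can add without it.
- Fallback (sets out from 1, returns at 2): CH2=CHMgBr with CeCl3 in THF at −78 °C gives racemic 1-ethenyl-2-methylcyclohex-2-en-1-ol F6, which is resolved by preparative chromatography on a chiral stationary phase; the S enantiomer is 2.

Step 2.
- What may go wrong: capture of the bromonium ion by the free hydroxyl (epoxide formation) or bromination of the vinyl group instead of the 1,2-shift; attack on the wrong face lowers the yield.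
- Fallback (sets out from 2, returns at 3): N-(trimethylsilyl)imidazole converts 2 into its trimethylsilyl ether F7. The preformed bromosulfonium salt Et2SBr·SbBrCl5 in MeNO2 at −25 °C delivers bromine without a nucleophilic counter-ion; the shift then ends by loss of the silyl group instead of a proton, and oxygen can no longer trap the bromonium ion.

Step 13.
- What may go wrong: bromide attack at the tertiary C11, or Lewis-acid rearrangement of the epoxide to a carbonyl compound.
- Fallback (sets out from 15 with step 11 left out, returns at 19): KN(SiMe3)2/PhNTf2 converts 15 into the alkenyl triflate with intact C10=C11 alkene F8. N-Bromosuccinimide in aqueous THF at 0 °C adds bromine and water anti across this alkene with water at the tertiary carbon. This gives 19 together with its 10S,11R diastereomer F9 in equal amounts; they are separated by preparative HPLC. Regiochemistry is then certain, at the price of half the material.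

## Further compounds

F1 | step 21 | methyl 3-(hydroxymethyl)-4-(methoxymethoxy)benzoate | COC(=O)c1ccc(OCOC)c(CO)c1
F2 | step 21 | methyl 3-(bromomethyl)-4-(methoxymethoxy)benzoate | COC(=O)c1ccc(OCOC)c(CBr)c1
F3 | step 21 | arylmethylzinc bromide from F2 | COC(=O)c1ccc(OCOC)c(C[Zn]Br)c1
F4 | step 21 | C14-hydroxy methyl ester, C1–C2 coupled (6S,7S,10R,11S,14S) | C=C(C)[C@@H](O)CC[C@](C)(O[Si](C)(C)C)[C@H](Br)CC[C@@]1(C)C(=C(C)CC[C@@H]1Br)Cc1cc(ccc1OCOC)C(=O)OC
F5 | step 21 | seco acid (6S,7S,10R,11S,14S) | C=C(C)[C@@H](O)CC[C@](C)(O[Si](C)(C)C)[C@H](Br)CC[C@@]1(C)C(=C(C)CC[C@@H]1Br)Cc1cc(ccc1OCOC)C(=O)O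
F6 | step 1 | racemic 1-ethenyl-2-methylcyclohex-2-en-1-ol | C=CC1(O)CCCC=C1C
F7 | step 2 | trimethylsilyl ether of 2 | C=C[C@@]1(O[Si](C)(C)C)CCCC=C1C
F8 | step 13 | alkenyl triflate with intact C10=C11 alkene (6S,7S,14S) | C=C(C)[C@@H](OCc1ccc(OC)cc1)CC/C(C)=C/CC[C@@]1(C)C(OS(=O)(=O)C(F)(F)F)=C(C)CC[C@@H]1Br
F9 | step 13 | 10S,11R diastereomer of 19 | C=C(C)[C@@H](OCc1ccc(OC)cc1)CC[C@@](C)(O)[C@@H](Br)CC[C@@]1(C)C(OS(=O)(=O)C(F)(F)F)=C(C)CC[C@@H]1Br
A1 | alternative 1 | E-alkenoic acid with cyclohexene and C1–aryl bond in place | OC(=O)CC/C(C)=C/CC[C@@]1(C)C(=C(C)CC[C@@H]1Br)Cc1cc(ccc1OCOC)C(=O)OCC[Si](C)(C)C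
A2 | alternative 1 | bromo γ-lactone with C10 and C11 set | O=C1CC[C@](C)(O1)[C@H](Br)CC[C@@]2(C)C(=C(C)CC[C@@H]2Br)Cc2cc(ccc2OCOC)C(=O)OCC[Si](C)(C)C
A3 | alternative 2 | 19-membered macrocyclic diene (C11 trifluoroacetate, aryl acetate) | C=C(C)[C@@H]1CC[C@](C)(OC(=O)C(F)(F)F)[C@H](Br)CC/C(C)=C/CC/C(C)=C/Cc2cc(ccc2OC(C)=O)C(=O)O1
A4 | alternative 2 | target as C11 trifluoroacetate and aryl acetate | C=C(C)[C@@H]1CC[C@](C)(OC(=O)C(F)(F)F)[C@H](Br)CC[C@@]2(C)C(=C(C)CC[C@@H]2Br)Cc2cc(ccc2OC(C)=O)C(=O)O1
A5 | alternative 3 | aryl iodide seco alcohol (C11 triethylsilyl ether, phenol tert-butyldimethylsilyl ether) | C=C(C)[C@@H](O)CC[C@](C)(O[Si](CC)(CC)CC)[C@H](Br)CC[C@@]1(C)C(=C(C)CC[C@@H]1Br)Cc1cc(I)ccc1O[Si](C)(C)C(C)(C)C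
A6 | alternative 3 | macrolactone as phenol tert-butyldimethylsilyl ether and C11 triethylsilyl ether | C=C(C)[C@@H]1CC[C@](C)(O[Si](CC)(CC)CC)[C@H](Br)CC[C@@]2(C)C(=C(C)CC[C@@H]2Br)Cc2cc(ccc2O[Si](C)(C)C(C)(C)C)C(=O)O1
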